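## Retrosynthetic overview

- The C12–C13 bond is made last. A lithiated (S)-but-3-en-2-yl carbamate (an α-oxygenated allyl carbanion) is joined to a primary decalin-ethyl boronic ester by a 1,2-metallate shift; C–B oxidation then gives the tertiary allylic alcohol and sets C13.
- The boronic ester comes from the C12 aldehyde by deoxygenative borylation. The aldehyde and an 8-O-acetyl protecting group both come from ozonolysis of a tricyclic enol ether.
- The enol ether comes from (5E,9E)-farnesylacetone by a catalyst-controlled bromonium polyene cyclisation, which sets C3, C5, C10, C9 and C8.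
- Ring order: ring A (bromocyclohexane), then ring B, then a temporary dihydropyran closed by the ketone oxygen. This ring delivers the C8 oxygen and is opened again in the ozonolysis.

Assumptions: (5E,9E)-farnesylacetone is bought as the single geometric isomer; the antipode of the cyclisation catalyst that gives the (3R) series drawn is chosen by a test run.

## Route

Step 1
Reactants: 1 (5E,9E)-6,10,14-trimethylpentadeca-5,9,13-trien-2-one ((E,E)-farnesylacetone)
Product: 3 (4aS,6aS,8R,10aR,10bS)-8-bromo-3,4a,7,7,10a-pentamethyl-4a,5,6,6a,7,8,9,10,10a,10b-decahydro-1H-benzo[f]chromene (trans-fused tricyclic enol ether; labdane numbering: 3-bromo-8,13-epoxy-14,15-dinorlabd-12-ene, ent series), via hydroxy ketone 2 (not isolated)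
Conditions: chiral 3,3'-diaryl-BINOL-derived thiophosphoramide (10 mol %), DBDMH (1.05 equiv), toluene/CH2Cl2, −90 °C; aq Na2S2O3 at −90 °C; crude, PPTS (cat.), benzene, reflux (Dean–Stark)
Reagents that add atoms: 1,3-dibromo-5,5-dimethylhydantoin (DBDMH), CC1(C)N(Br)C(=O)N(Br)C1=O; water, O (its oxygen is in 2 only and leaves again on dehydration)
Why: Proposed new method: catalytic enantioselective bromonium-initiated polyene cyclisation is known with arene and phenol terminators, and ketone-terminated bromo- and mercuri-cyclisations of geranylacetone-type polyenes are known in racemic form (closest known types); here the chiral Lewis base–Br+ complex attacks one face of the terminal, most electron-rich alkene (sets C3), the E,E-triene closes ring A and ring B through chair–chair antiperiplanar additions (sets C5, C10 and C9, trans fusion, equatorial Br), the ketone oxygen captures the C8 cation anti to the new C9–C10 bond (sets C8, oxygen equatorial), and acid-catalysed dehydration funnels the hemiketal/hydroxy ketone 2 into the endocyclic enol ether 3.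

Step 2
Reactants: 3 tricyclic bromo enol ether
Product: 4 2-[(1S,2S,4aS,6R,8aR)-2-acetoxy-6-bromo-2,5,5,8a-tetramethyldecahydronaphthalen-1-yl]acetaldehyde
Conditions: O3, CH2Cl2, −78 °C; then Me2S, −78 °C to rt
Reagents that add atoms: ozone, [O-][O+]=O
Why: Ozonolysis (Criegee cleavage) of the electron-rich enol-ether double bond turns C12 into the aldehyde and C13 into the acetyl group of an 8-O-acetate that protects the tertiary alcohol; no stereocentre is touched and the C–Br bond is inert to ozone.

Step 3
Reactants: 4 acetoxy aldehyde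
Product: 6 (1S,2S,4aS,6R,8aR)-6-bromo-2,5,5,8a-tetramethyl-1-[2-(4,4,5,5-tetramethyl-1,3,2-dioxaborolan-2-yl)ethyl]decahydronaphthalen-2-yl acetate, via tosylhydrazone 5 (not isolated)
Conditions: TsNHNH2 (1.05 equiv), MeOH, rt, evaporate; NaH (1.05 equiv), toluene, rt; HBpin (1.5 equiv), 110 °C
Reagents that add atoms: pinacolborane, CC1(C)OBOC1(C)C; p-toluenesulfonyl hydrazide, Cc1ccc(cc1)S(=O)(=O)NN (its atoms are in 5 only)
Why: Condensation to the tosylhydrazone, Bamford–Stevens fragmentation of its sodium salt to the diazoalkane and insertion of the diazo carbon into the B–H bond (borate formation, 1,2-hydride shift, loss of N2; transition-metal-free reductive borylation of tosylhydrazones) give the primary boronic ester without touching any stereocentre, the equatorial neopentyl bromide or the hindered tertiary acetate.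

Step 4
Reactants: 7 (S)-but-3-en-2-ol
Product: 8 (S)-but-3-en-2-yl N,N-diisopropylcarbamate
Conditions: iPr2NCOCl (1.2 equiv), Et3N (1.5 equiv), CH2Cl2, reflux
Reagents that add atoms: N,N-diisopropylcarbamoyl chloride, CC(C)N(C(C)C)C(Cl)=O
Why: O-Carbamoylation (acyl substitution at the carbamoyl chloride) installs the group that directs α-lithiation and later leaves; the carbinol C–O bond is not broken, so the S configuration is kept.

Step 5
Reactants: 8 (S)-but-3-en-2-yl N,N-diisopropylcarbamate; 6 decalin-ethyl pinacol boronic ester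
Product: 13 (1S,2S,4aS,6R,8aR)-6-bromo-1-[(3R)-3-hydroxy-3-methylpent-4-en-1-yl]-2,5,5,8a-tetramethyldecahydronaphthalen-2-ol (target), via lithiated carbamate 9 (not isolated), via boronate complex 10 (not isolated), via tertiary boronic ester 11 (not isolated), via acetoxy alcohol 12 (not isolated)
Conditions: 8 (1.5 equiv), s-BuLi (1.4 equiv), TMEDA (1.5 equiv), Et2O, −78 °C, 30 min; 6 (1.0 equiv) in Et2O, −78 °C, 1 h; MgBr2·OEt2/MeOH, −78 °C to rt; then 2 M NaOH, 30% H2O2, THF, 0 °C to rt; then MeOH, 45 °C
Reagents that add atoms: hydrogen peroxide, OO; sec-butyllithium, [Li]C(C)CC (its lithium is in 9 and 10 only)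
Why: Proposed new method: Hoppe–Aggarwal lithiation–borylation is established for γ-substituted secondary allylic carbamates and for propargylic ones (closest known type) and is extended here to the γ-unsubstituted but-3-en-2-yl carbamate; s-BuLi removes the carbinol proton with retention to give the configurationally stable α-oxygenated allyllithium 9 (a carbanion at what is normally an electrophilic carbinol carbon), which adds to boron with retention (α-attack is the only productive one, since a γ-adduct has no leaving group for a 1,2-shift and can revert), the C12 alkyl group migrates anti to the departing carbamate (inversion), stereoretentive C–B oxidation gives 13R, and the alkaline peroxide/MeOH finally saponifies the 8-acetate.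

## Compound list

1 | (5E,9E)-6,10,14-trimethylpentadeca-5,9,13-trien-2-one ((E,E)-farnesylacetone) | CC(=O)CC/C=C(\C)CC/C=C(\C)CCC=C(C)C | starting material
2 | 4-[(1S,2S,4aS,6R,8aR)-6-bromo-2-hydroxy-2,5,5,8a-tetramethyldecahydronaphthalen-1-yl]butan-2-one (open form of the cyclic hemiketal) | CC(=O)CC[C@H]1[C@]2(C)CC[C@@H](Br)C(C)(C)[C@H]2CC[C@]1(C)O | intermediate
3 | (4aS,6aS,8R,10aR,10bS)-8-bromo-3,4a,7,7,10a-pentamethyl-4a,5,6,6a,7,8,9,10,10a,10b-decahydro-1H-benzo[f]chromene | CC1=CC[C@H]2[C@]3(C)CC[C@@H](Br)C(C)(C)[C@H]3CC[C@]2(C)O1 | intermediate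
4 | 2-[(1S,2S,4aS,6R,8aR)-2-acetoxy-6-bromo-2,5,5,8a-tetramethyldecahydronaphthalen-1-yl]acetaldehyde | O=CC[C@H]1[C@]2(C)CC[C@@H](Br)C(C)(C)[C@H]2CC[C@]1(C)OC(C)=O | intermediate
5 | N-tosylhydrazone of aldehyde 4 | Cc1ccc(cc1)S(=O)(=O)N/N=C/C[C@H]1[C@]2(C)CC[C@@H](Br)C(C)(C)[C@H]2CC[C@]1(C)OC(C)=O | intermediate
6 | (1S,2S,4aS,6R,8aR)-6-bromo-2,5,5,8a-tetramethyl-1-[2-(4,4,5,5-tetramethyl-1,3,2-dioxaborolan-2-yl)ethyl]decahydronaphthalen-2-yl acetate | CC1(C)OB(CC[C@H]2[C@]3(C)CC[C@@H](Br)C(C)(C)[C@H]3CC[C@]2(C)OC(C)=O)OC1(C)C | intermediate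
7 | (S)-but-3-en-2-ol | C=C[C@H](C)O | starting material
8 | (S)-but-3-en-2-yl N,N-diisopropylcarbamate | C=C[C@H](C)OC(=O)N(C(C)C)C(C)C | intermediate
9 | (S)-2-lithiobut-3-en-2-yl N,N-diisopropylcarbamate (TMEDA-solvated) | C=C[C@]([Li])(C)OC(=O)N(C(C)C)C(C)C | intermediate
10 | lithium boronate complex of 6 and 9 (boron bound to C12, C13 and pinacol; carbamate still on C13) | C=C[C@](C)(OC(=O)N(C(C)C)C(C)C)[B-]1(CC[C@H]2[C@]3(C)CC[C@@H](Br)C(C)(C)[C@H]3CC[C@]2(C)OC(C)=O)OC(C)(C)C(C)(C)O1.[Li+] | intermediate
11 | (1S,2S,4aS,6R,8aR)-6-bromo-2,5,5,8a-tetramethyl-1-[(3S)-3-methyl-3-(4,4,5,5-tetramethyl-1,3,2-dioxaborolan-2-yl)pent-4-en-1-yl]decahydronaphthalen-2-yl acetate | C=C[C@@](C)(CC[C@H]1[C@]2(C)CC[C@@H](Br)C(C)(C)[C@H]2CC[C@]1(C)OC(C)=O)B3OC(C)(C)C(C)(C)O3 | intermediate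
12 | (1S,2S,4aS,6R,8aR)-6-bromo-1-[(3R)-3-hydroxy-3-methylpent-4-en-1-yl]-2,5,5,8a-tetramethyldecahydronaphthalen-2-yl acetate | C=C[C@](C)(O)CC[C@H]1[C@]2(C)CC[C@@H](Br)C(C)(C)[C@H]2CC[C@]1(C)OC(C)=O | intermediate
13 | (1S,2S,4aS,6R,8aR)-6-bromo-1-[(3R)-3-hydroxy-3-methylpent-4-en-1-yl]-2,5,5,8a-tetramethyldecahydronaphthalen-2-ol | C=C[C@](C)(O)CC[C@H]1[C@]2(C)CC[C@@H](Br)C(C)(C)[C@H]2CC[C@]1(C)O | target

## Step count and risks

Total steps: 5. Longest linear sequence: 4 steps (1 → 3 → 4 → 6 → 13; steps 1, 2, 3 and 5).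

Steps most likely to fail:

Step 1 (enantioselective bromocyclisation). The risks are low ee with a non-aromatic terminator, an incomplete second ring closure, and further bromination of the enol ether. The fallback sets out from 1 and comes back at 3. The cyclisation is run without asymmetric induction, using bromodiethylsulfonium bromopentachloroantimonate (BDSB) in MeNO2 at −25 °C, followed by the same aqueous work-up and PPTS dehydration. This gives hydroxy ketone 2 together with the mirror-image hydroxy ketone F1, and then racemic enol ether, that is 3 together with the mirror-image enol ether F2. The racemate is resolved by preparative chiral SFC; F2 is discarded and 3 goes on to step 2.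

Step 3 (deoxygenative borylation). The risks are a 1,2-H shift of the unstabilised diazoalkane to the alkene, azine formation, and attack on the acetate under hot basic hydride conditions. The fallback sets out from 4 and comes back at 6. The aldehyde is reduced with NaBH4 in MeOH at 0 °C to the acetoxy alcohol F3. This is converted with I2, PPh3 and imidazole into the primary iodide F4; the acetyl group on O8 prevents closure to a tetrahydrofuran. Copper-catalysed borylation (CuI, PPh3, LiOMe, B2pin2, DMF, rt) then gives 6, since the primary iodide reacts well before the hindered secondary bromide.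

Step 5 (lithiation–borylation). The risks are γ- instead of α-borylation at the unsubstituted allyl terminus, loss of configuration of 9, and loss of the acetate to excess carbanion; the retentive course of the borylation is assumed by analogy. The fallback sets out from 6 and comes back at 13. The coupling partner is changed to the silyl-alkynyl carbamate (S)-4-(trimethylsilyl)but-3-yn-2-yl N,N-diisopropylcarbamate F5, made from commercial (S)-4-(trimethylsilyl)but-3-yn-2-ol and the same carbamoyl chloride. Propargylic secondary carbamates are an established substrate class for this reaction. The same one-pot sequence (s-BuLi/TMEDA, addition of 6, 1,2-shift, NaOH/H2O2, then MeOH at 45 °C, which also removes the acetate and the C-silyl group) gives the ethynyl diol (1S,2S,4aS,6R,8aR)-6-bromo-1-[(3R)-3-hydroxy-3-methylpent-4-yn-1-yl]-2,5,5,8a-tetramethyldecahydronaphthalen-2-ol F6. Lindlar semi-hydrogenation (Pd/CaCO3/Pb, quinoline, H2, 1 atm, EtOAc) then gives 13.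

Further compounds
F1 | step 1 | 4-[(1R,2R,4aR,6S,8aS)-6-bromo-2-hydroxy-2,5,5,8a-tetramethyldecahydronaphthalen-1-yl]butan-2-one (mirror image of 2) | CC(=O)CC[C@@H]1[C@@]2(C)CC[C@H](Br)C(C)(C)[C@@H]2CC[C@@]1(C)O
F2 | step 1 | (4aR,6aR,8S,10aS,10bR)-8-bromo-3,4a,7,7,10a-pentamethyl-4a,5,6,6a,7,8,9,10,10a,10b-decahydro-1H-benzo[f]chromene (mirror image of 3) | CC1=CC[C@@H]2[C@@]3(C)CC[C@H](Br)C(C)(C)[C@@H]3CC[C@@]2(C)O1
F3 | step 3 | (1S,2S,4aS,6R,8aR)-6-bromo-1-(2-hydroxyethyl)-2,5,5,8a-tetramethyldecahydronaphthalen-2-yl acetate | OCC[C@H]1[C@]2(C)CC[C@@H](Br)C(C)(C)[C@H]2CC[C@]1(C)OC(C)=O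
F4 | step 3 | (1S,2S,4aS,6R,8aR)-6-bromo-1-(2-iodoethyl)-2,5,5,8a-tetramethyldecahydronaphthalen-2-yl acetate | ICC[C@H]1[C@]2(C)CC[C@@H](Br)C(C)(C)[C@H]2CC[C@]1(C)OC(C)=O
F5 | step 5 | (S)-4-(trimethylsilyl)but-3-yn-2-yl N,N-diisopropylcarbamate | C[C@H](OC(=O)N(C(C)C)C(C)C)C#C[Si](C)(C)C
F6 | step 5 | (1S,2S,4aS,6R,8aR)-6-bromo-1-[(3R)-3-hydroxy-3-methylpent-4-yn-1-yl]-2,5,5,8a-tetramethyldecahydronaphthalen-2-ol | C#C[C@](C)(O)CC[C@H]1[C@]2(C)CC[C@@H](Br)C(C)(C)[C@H]2CC[C@]1(C)O
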